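## The problem

Compound 26 is a eudesmane, numbered here in the usual way: ring A = C1–C5 and C10, ring B = C5–C10, C14 on C10, C15 on C4, C11–C13 the three-carbon unit on C7. The two six-membered rings share the C5–C10 bond, and because the tetrasubstituted C4=C5 alkene runs into the fusion, C10 is the only fusion stereocentre: a methyl-bearing quaternary carbon that no later centre can correct. The other three stereocentres are C3 (S, allylic acyloxy), C7 (R, acrylate-bearing) and C8 (R, acetoxy). Together with C10 (R) they place all four substituents on the β face, so the C8 acetate is axial and syn to C14, while C3 lies across ring A from C10 and can only be reached through the ring conformation. C10 can direct C7 and C8 through a chair of ring B in which C14 is axial, but that chair places an oxygen at C8 equatorial, so a correction at C8 is part of the task. The fragile groups are the methyl 2-alkylacrylate (conjugate addition, conjugate reduction, lactonisation onto a free 8β-hydroxyl), the neighbouring acetate, the allylic C3 ester (ionisation, elimination) and the (E)-3-methylpent-2-enoate, whose geometry is lost once a dienolate or ketene forms. The enabling feature is that C7 and C8 are adjacent ring-B carbons carrying a propenyl-type unit and an oxygen. That is a homoallylic alcohol with its alkene at C11=C13, which is what an aldehyde at C8 and a prenyl alkene at C7=C11 deliver in an ene reaction; the C4=C5 enone of ring A holds the two arms (C9 on C10, C6 on C5) on a rigid frame.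

## Retrosynthesis

**C3 ester.** The C3–O acyl bond is cut first, giving allylic alcohol 24 and acid 25. The dienoate-prone ester and the ionisable allylic C–O bond are the most delicate parts of 26, and placing them last keeps them away from every oxidant and hydride of the route. The forward reaction only has to acylate a secondary allylic alcohol without isomerising 25.

**C3 carbinol.** Alcohol 24 is traced to enone 23. Keeping C3 as a ketone until the penultimate step keeps C4=C5 electron-poor, hence inert to the allylic oxidation and chlorite steps. The reduction must be 1,2-selective in the presence of the acrylate and must deliver hydride to the α face.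

**Acrylate.** No skeletal bond is cut: ester 23 comes from acid 22, this from allylic alcohol 20, and 20 from the isopropenyl compound 19 by oxidation of the C12 methyl group. The alternative, building the acrylate by forming C7–C11 next to an oxygenated C8, would add a C–C bond construction that the ring closure already provides. The forward sequence needs the C8 oxygen capped, otherwise the 8β-hydroxyl and C12 would close to a lactone.

**C8 configuration.** Acetate 19 comes from axial alcohol 18, which is reached from equatorial alcohol 16 through diketone 17. A direct displacement at C8 would force the nucleophile along the axial trajectory that C14 blocks; a hydride reduction uses the same blockade to advantage.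

**C7–C8 (key).** Cutting the C7–C8 bond of 16 opens ring B to the monocyclic enone aldehyde 14. This removes a ring and both ring-B stereocentres at once and leaves a single stereocentre, C10. Cuts at C5–C6 or C9–C10 would instead demand a ring closure onto a tetrasubstituted or quaternary carbon. The forward reaction must form one C–C bond with control of C7 and C8 from C10 and place the alkene at C11=C13.

**Prenyl arm and enone.** The C7=C11 alkene of 14 is cut by cross-metathesis logic to allyl compound 12 and 2-methylbut-2-ene 13. The C5–C6 bond of 12 is then cut to vinylogous ester 10 and an allyl Grignard reagent; the addition and acid-induced transposition create the enone and unmask the aldehyde together. A prenyl nucleophile cannot be used directly because it would add through its tertiary terminus.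

**C8 aldehyde.** Acetal 10 comes from aldehyde 9, and 9 from the terminal alkene of 7 by oxidative cleavage. The acetal is needed only to carry C8 through the Grignard step.

**C10.** The C9–C10 bond of 7 is cut to the racemic allyl β-keto ester 6, which comes from 5, and 5 from vinylogous ester 2 and allyl chloroformate 3; 2 is made from dione 1. The forward step must create the quaternary centre enantioselectively from an enolate with no second coordinating group, the situation for which decarboxylative allylation was developed.

## Roads not taken

**Alternative 1:** The cut is the fusion bond C5–C10, leading back to the ten-membered (1(10)E,4E)-germacradiene A2. Forward, catalytic TsOH protonates C1, C5 of the C4=C5 alkene attacks the C10 cation across the ring, and loss of H5 gives eudesmadiene A1. A1 already holds the C3 oxygen, the C8 acetate and the acrylate in the right configurations, so only desilylation and esterification remain. In this respect the road is clearly better than the chosen plan, which needs eight steps after its ring closure. Its weak points lie elsewhere: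
- The whole difficulty moves into A2: a ten-membered ring with two E-trisubstituted alkenes, three stereocentres and an acrylate has no short entry, and such dienes rearrange to elemanes on warming.
- After cyclisation the C4 cation sits beside the silyloxy-bearing C3, so a 1,2-hydride shift from C3 or loss of a C15 or C3 proton can compete with loss of H5.
- The configuration at C10 depends on which ring conformer reacts.

Against the short endgame the chosen plan sets a precursor (14) reachable by eight precedented steps, a ring closure whose termination is an intramolecular hydrogen transfer and therefore regiodefined, and catalyst control over C10.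

**Alternative 2:** The cut is C9–C10. Forward, KOt-Bu converts phenol tosylate A4 into its phenolate, whose para carbon (C10, already bearing C14) displaces the primary tosylate at C9; this closes ring B and leaves the cross-conjugated dienone A3. The road is convergent, takes ring A from a cheap aromatic and forms the quaternary centre and ring B in one step, which is as good as the chosen plan. Its weak points are these:
- C7 and C8 must be built separately in the acyclic chain of A4, and C10 then depends on relayed induction from them.
- A3 carries an extra C1=C2 alkene that must be removed in the presence of the isopropenyl group; a hydrogenation catalyst such as RhCl(PPh3)3 does not distinguish the two reliably.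
- The dienone is open to dienone–phenol rearrangement under acid.
- The 8α-oxygen of A3 still needs the same inversion.

The chosen plan derives C7 and C8 from C10 in one step and creates no unsaturation that has to be taken out again.

**Alternative 3:** The cuts are C5–C6 and C9–C10. Forward, 2-silyloxydiene A7 adds across the methyl-bearing alkene of quinone A6 under a chiral titanium Lewis acid made from TiCl2(O-i-Pr)2 and 1,1'-bi-2-naphthol and chelated between the C4 carbonyl and C3 methoxy oxygens. The product is the cis-fused adduct A5, with quaternary C10 and a C8 silyl enol ether. This road forms two C–C bonds, ring B and the quaternary centre in its first step from achiral commercial materials. That is better than the chosen plan, which spends four steps before C10 is set. For 26, however, A5 is over-oxidised and under-substituted: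
- The C1 carbonyl must be deleted.
- C15 must be added at C4 and C4=C5 generated, which discards the C5 stereocentre.
- The entire C11–C13 unit must be attached beside the C8 ketone with C7-versus-C9 regiocontrol and stereocontrol.
- Asymmetric induction for a simple 2-silyloxydiene with this quinone is the least precedented element.

The chosen plan is slower to its first stereocentre, but one ring closure then supplies the C7 side chain and both ring-B stereocentres with nothing to remove.

Key step: step 9

Assumption: the t-Bu-PHOX ligand is taken to impose the same facial sense on the vinylogous-ester enolate as on the 2-methylcyclohexanone enolate, which makes the (R)-ligand the one that delivers (R)-7; if the sense is reversed for this substrate, the (S)-ligand is used with no other change.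

## Route

Step 1
Reactants: 1 2-methylcyclohexane-1,3-dione
Product: 2 3-isobutoxy-2-methylcyclohex-2-en-1-one
Conditions: i-BuOH, TsOH·H2O (cat.), toluene, reflux, Dean–Stark
Reagents that add atoms: 2-methylpropan-1-ol, CC(C)CO
Why: Acid-catalysed condensation of the cyclic 1,3-dione with the alcohol under azeotropic water removal gives the vinylogous ester; the dione is symmetric, so only one product can form.

Step 2
Reactants: 2 3-isobutoxy-2-methylcyclohex-2-en-1-one; 3 allyl chloroformate
Product: 5 allyl 4-isobutoxy-3-methyl-2-oxocyclohex-3-ene-1-carboxylate (racemic), via lithium dienolate 4 (not isolated)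
Conditions: LiN(i-Pr)2 (2.1 equiv), THF, −78 °C; then 3, −78 → −20 °C; aq. NH4Cl
Reagents that add atoms: none
Why: Kinetic deprotonation of a vinylogous ester takes place at the α′ carbon, and C-acylation of the lithium dienolate by the chloroformate gives the β-keto ester (Claisen-type acylation); the second equivalent of base deprotonates the product as it forms and prevents proton exchange with unreacted 4.

Step 3
Reactants: 5 allyl 4-isobutoxy-3-methyl-2-oxocyclohex-3-ene-1-carboxylate (racemic)
Product: 6 allyl 4-isobutoxy-1,3-dimethyl-2-oxocyclohex-3-ene-1-carboxylate (racemic)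
Conditions: MeI, Cs2CO3, MeCN, 50 °C
Reagents that add atoms: iodomethane, CI
Why: C-methylation of the stabilised β-keto ester enolate under carbonate base; the product is deliberately racemic because this stereocentre is erased and rebuilt in step 4.

Step 4
Reactants: 6 allyl 4-isobutoxy-1,3-dimethyl-2-oxocyclohex-3-ene-1-carboxylate (racemic)
Product: 7 (6R)-6-allyl-3-isobutoxy-2,6-dimethylcyclohex-2-en-1-one
Conditions: Pd2(dba)3 (2.5 mol %), (R)-t-Bu-PHOX [(R)-4-tert-butyl-2-(2-diphenylphosphanylphenyl)-4,5-dihydrooxazole, 6.25 mol %], toluene, 25 °C
Reagents that add atoms: none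
Why: Decarboxylative asymmetric allylic alkylation (enantioselective Tsuji allylation): zerovalent palladium ionises the allyl ester, CO2 is lost, and the palladium enolate–allyl pair recombines at the α′ carbon inside the chiral P,N-ligand sphere, setting quaternary C10 as R. Both enantiomers of 6 pass through the same achiral enolate, so the step is stereoconvergent, and the enolate is regiodefined by the position of the ester.

Step 5
Reactants: 7 (6R)-6-allyl-3-isobutoxy-2,6-dimethylcyclohex-2-en-1-one
Product: 9 2-[(1R)-4-isobutoxy-1,3-dimethyl-2-oxocyclohex-3-en-1-yl]acetaldehyde, via vicinal diol 8 (not isolated)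
Conditions: OsO4 (2 mol %), NaIO4 (4 equiv), 2,6-lutidine, 1,4-dioxane/H2O 3:1, rt
Reagents that add atoms: osmium tetroxide, O=[Os](=O)(=O)=O (catalytic oxygen carrier); sodium periodate, [Na+].[O-]I(=O)(=O)=O (terminal oxidant)
Why: Lemieux–Johnson cleavage: OsO4 dihydroxylates the monosubstituted alkene to 8 and NaIO4 cleaves the diol to the aldehyde; the tetrasubstituted, carbonyl-conjugated alkene of the vinylogous ester is too hindered to compete, and 2,6-lutidine suppresses α-hydroxy ketone by-products.

Step 6
Reactants: 9 2-[(1R)-4-isobutoxy-1,3-dimethyl-2-oxocyclohex-3-en-1-yl]acetaldehyde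
Product: 10 (6R)-6-(2,2-dimethoxyethyl)-3-isobutoxy-2,6-dimethylcyclohex-2-en-1-one
Conditions: MeOSiMe3 (2.5 equiv), Me3SiOTf (2 mol %), CH2Cl2, −78 °C; pyridine
Reagents that add atoms: methoxytrimethylsilane, CO[Si](C)(C)C
Why: Noyori acetalisation with an alkoxysilane and catalytic silyl triflate is selective for aldehydes at −78 °C and is aprotic, so the vinylogous ester, which would exchange its alkoxy group in acidic methanol, is left alone; the acetal carries C8 through the Grignard step.

Step 7
Reactants: 10 (6R)-6-(2,2-dimethoxyethyl)-3-isobutoxy-2,6-dimethylcyclohex-2-en-1-one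
Product: 12 2-[(1R)-1,3-dimethyl-4-oxo-2-(prop-2-en-1-yl)cyclohex-2-en-1-yl]acetaldehyde, via tertiary allylic alcohol 11 (not isolated)
Conditions: CH2=CHCH2MgBr (1.5 equiv), THF, −78 → 0 °C; then 1 M aq. HCl, THF, rt
Reagents that add atoms: allylmagnesium bromide, C=CC[Mg]Br; water, O
Why: Stork–Danheiser transposition: the allyl Grignard reagent adds 1,2 to the vinylogous ester carbonyl (C5) to give 11, and aqueous acid hydrolyses the enol ether and eliminates the tertiary hydroxyl, which places the enone at C3/C4=C5 with the allyl group on C5. The same acid releases the C8 aldehyde from its dimethyl acetal; C10 is not touched.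

Step 8
Reactants: 12 2-[(1R)-1,3-dimethyl-4-oxo-2-(prop-2-en-1-yl)cyclohex-2-en-1-yl]acetaldehyde; 13 2-methylbut-2-ene
Product: 14 2-[(1R)-1,3-dimethyl-2-(3-methylbut-2-en-1-yl)-4-oxocyclohex-2-en-1-yl]acetaldehyde
Conditions: second-generation Hoveyda–Grubbs catalyst RuCl2(H2IMes)(=CH-C6H4-2-O-i-Pr) (5 mol %), 13 (large excess)/CH2Cl2, 40 °C, sealed vessel
Reagents that add atoms: none
Why: Olefin cross-metathesis with 2-methylbut-2-ene as isopropylidene donor turns the terminal allyl group into the prenyl group; the tetrasubstituted enone alkene is inert to the ruthenium carbene and the aldehyde is tolerated.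

Step 9
Reactants: 14 2-[(1R)-1,3-dimethyl-2-(3-methylbut-2-en-1-yl)-4-oxocyclohex-2-en-1-yl]acetaldehyde
Product: 16 (7R,8S,10R)-8α-hydroxyeudesma-4,11-dien-3-one, via chloro(methyl)aluminium alkoxide 15 (not isolated)
Conditions: Me2AlCl (2.2 equiv, 1 M in hexane), CH2Cl2, −78 → −20 °C; 1 M aq. HCl, 0 °C
Reagents that add atoms: none
Why: Me2AlCl binds the aldehyde oxygen and the C7=C11 alkene attacks C8 through C7 in a concerted but asynchronous type-1 carbonyl-ene reaction: positive charge builds at tertiary C11 while a hydrogen of a C11 methyl group passes to oxygen and the alkene re-forms as C11=C13, after which loss of methane from the aluminium-bound alcohol gives the non-acidic alkoxide 15, hydrolysed on work-up. The closest known reaction is the Lewis-acid-promoted cyclisation of citronellal to isopulegol, which has the same aldehyde, three-atom tether and trisubstituted alkene. Ring B closes as a six-membered ring through a chair transition state in which both π bonds are exocyclic to the new ring, the tether being C9–C10–C5–C6 with C5 held trigonal by the enone. C8 is set because the complexed carbonyl oxygen takes the equatorial position, the axial one being 1,3-diaxial to C14 on C10. C7 is set because the dimethylvinyl arm must also lie equatorial for a methyl hydrogen to reach the equatorial oxygen, so C10 (R) dictates 7R and 8S, that is 7β-isopropenyl and 8α-hydroxyl. The step needs the aldehyde and not the enone to act as enophile and needs bonding at C7 and not at C11: the enone carbonyl cannot reach the alkene, and Markovnikov polarisation together with six- over seven-membered closure directs bonding to C7. Me2AlCl is chosen because it also scavenges protons, which suppresses acid-induced migration of the skipped C7=C11 alkene toward the enone and stepwise cationic (Prins) pathways.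

Step 10
Reactants: 16 (7R,8S,10R)-8α-hydroxyeudesma-4,11-dien-3-one
Product: 17 (7R,10R)-eudesma-4,11-diene-3,8-dione
Conditions: Dess–Martin periodinane, NaHCO3, CH2Cl2, 0 °C → rt
Reagents that add atoms: none
Why: Dess–Martin oxidation of the equatorial secondary alcohol under buffered, non-basic conditions gives the β,γ-unsaturated ketone without moving C11=C13 into conjugation; the isopropenyl group at C7 is already in the more stable equatorial position, so C7 is not at risk.

Step 11
Reactants: 17 (7R,10R)-eudesma-4,11-diene-3,8-dione
Product: 18 (7R,8R,10R)-8β-hydroxyeudesma-4,11-dien-3-one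
Conditions: LiBH(s-Bu)3 (1.05 equiv), THF, −78 °C; aq. NH4Cl
Reagents that add atoms: none
Why: Bulky trialkylborohydride reduction: hydride reaches C8 equatorially from the α face because the axial β trajectory is blocked by C14, which gives the axial 8β-alcohol (the isopulegone to neoisopulegol precedent). The saturated ketone reacts far faster at −78 °C than the tetrasubstituted, β,β-disubstituted enone, so one equivalent is selective.

Step 12
Reactants: 18 (7R,8R,10R)-8β-hydroxyeudesma-4,11-dien-3-one
Product: 19 (7R,8R,10R)-8β-acetoxyeudesma-4,11-dien-3-one
Conditions: Ac2O, pyridine, DMAP (cat.), CH2Cl2, rt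
Reagents that add atoms: acetic anhydride, CC(=O)OC(C)=O
Why: DMAP-catalysed acetylation of the hindered axial alcohol; capping C8 now prevents lactonisation onto C12 once that carbon is oxidised.

Step 13
Reactants: 19 (7R,8R,10R)-8β-acetoxyeudesma-4,11-dien-3-one
Product: 20 (7R,8R,10R)-8β-acetoxy-12-hydroxyeudesma-4,11(13)-dien-3-one
Conditions: SeO2 (30 mol %), t-BuOOH (3 equiv), CH2Cl2, 0 °C → rt
Reagents that add atoms: selenium dioxide, O=[Se]=O (oxygen carrier); tert-butyl hydroperoxide, CC(C)(C)OO (terminal oxidant)
Why: Selenium dioxide allylic oxidation (ene reaction, then [2,3]-sigmatropic shift) of the 1,1-disubstituted alkene at its methyl group is a standard conversion of isopropenyl groups in eudesmanes. The C4=C5 alkene is deactivated by conjugation with the C3 ketone, and the C7 methine is hindered and inductively deactivated by the adjacent acetoxy group; any enal 21 formed alongside converges in step 14.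

Step 14
Reactants: 20 (7R,8R,10R)-8β-acetoxy-12-hydroxyeudesma-4,11(13)-dien-3-one
Product: 22 (7R,8R,10R)-8β-acetoxy-3-oxoeudesma-4,11(13)-dien-12-oic acid, via enal 21 (not isolated)
Conditions: MnO2, CH2Cl2, rt; filter; then NaClO2, NaH2PO4, 2-methylbut-2-ene, t-BuOH/H2O, 0 °C → rt
Reagents that add atoms: sodium chlorite, [Na+].[O-]Cl=O
Why: MnO2 oxidises only the allylic primary alcohol to enal 21, and Pinnick oxidation with a hypochlorite scavenger converts the α,β-unsaturated aldehyde into the acid without touching the alkenes, the enone or the acetate.

Step 15
Reactants: 22 (7R,8R,10R)-8β-acetoxy-3-oxoeudesma-4,11(13)-dien-12-oic acid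
Product: 23 methyl (7R,8R,10R)-8β-acetoxy-3-oxoeudesma-4,11(13)-dien-12-oate
Conditions: MeI, K2CO3, DMF, rt
Reagents that add atoms: iodomethane, CI
Why: O-alkylation of the carboxylate with MeI under mild carbonate base; diazoalkane reagents are avoided because they can add to the acrylate as 1,3-dipoles.

Step 16
Reactants: 23 methyl (7R,8R,10R)-8β-acetoxy-3-oxoeudesma-4,11(13)-dien-12-oate
Product: 24 methyl (3S,7R,8R,10R)-8β-acetoxy-3β-hydroxyeudesma-4,11(13)-dien-12-oate
Conditions: NaBH4, CeCl3·7H2O, MeOH, −78 → −40 °C; aq. NH4Cl
Reagents that add atoms: none
Why: Luche reduction: the cerium-modified borohydride reduces the enone 1,2 and leaves the acrylate and both esters. Axial delivery of hydride to C3 from the α face of the ring-A half-chair, whose conformation is fixed by axial C14, gives the pseudo-equatorial 3β-alcohol (3S), as with steroidal 4-en-3-ones.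

Step 17
Reactants: 24 methyl (3S,7R,8R,10R)-8β-acetoxy-3β-hydroxyeudesma-4,11(13)-dien-12-oate; 25 (E)-3-methylpent-2-enoic acid
Product: 26 methyl (3S,7R,8R,10R)-8β-acetoxy-3β-[(E)-3-methylpent-2-enoyloxy]eudesma-4,11(13)-dien-12-oate (CNP0118541.1)
Conditions: DCC, DMAP (cat.), CH2Cl2, 0 °C → rt
Reagents that add atoms: none
Why: Steglich esterification with retention at C3; carbodiimide activation avoids the acid chloride and tertiary amine combination that isomerises 3,3-disubstituted acryloyl units through ketene or dienolate intermediates, so the E geometry of 25 should be carried into 26.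

## Compound list

1 | 2-methylcyclohexane-1,3-dione | CC1C(=O)CCCC1=O | starting material
2 | 3-isobutoxy-2-methylcyclohex-2-en-1-one | CC1=C(OCC(C)C)CCCC1=O | intermediate
3 | allyl chloroformate | C=CCOC(Cl)=O | starting material
4 | lithium 5-isobutoxy-6-methylcyclohexa-1,5-dien-1-olate (kinetic dienolate of 2) | [Li]OC1=CCCC(OCC(C)C)=C1C | intermediate (not isolated)
5 | allyl 4-isobutoxy-3-methyl-2-oxocyclohex-3-ene-1-carboxylate (racemic) | C=CCOC(=O)C1CCC(OCC(C)C)=C(C)C1=O | intermediate
6 | allyl 4-isobutoxy-1,3-dimethyl-2-oxocyclohex-3-ene-1-carboxylate (racemic) | C=CCOC(=O)C1(C)CCC(OCC(C)C)=C(C)C1=O | intermediate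
7 | (6R)-6-allyl-3-isobutoxy-2,6-dimethylcyclohex-2-en-1-one | O=C1C(C)=C(OCC(C)C)CC[C@]1(C)CC=C | intermediate
8 | (6R)-6-(2,3-dihydroxypropyl)-3-isobutoxy-2,6-dimethylcyclohex-2-en-1-one (both carbinol epimers) | O=C1C(C)=C(OCC(C)C)CC[C@]1(C)CC(O)CO | intermediate (not isolated)
9 | 2-[(1R)-4-isobutoxy-1,3-dimethyl-2-oxocyclohex-3-en-1-yl]acetaldehyde | O=C1C(C)=C(OCC(C)C)CC[C@]1(C)CC=O | intermediate
10 | (6R)-6-(2,2-dimethoxyethyl)-3-isobutoxy-2,6-dimethylcyclohex-2-en-1-one | O=C1C(C)=C(OCC(C)C)CC[C@]1(C)CC(OC)OC | intermediate
11 | (6R)-1-allyl-6-(2,2-dimethoxyethyl)-3-isobutoxy-2,6-dimethylcyclohex-2-en-1-ol (both C1 epimers) | C=CCC1(O)C(C)=C(OCC(C)C)CC[C@]1(C)CC(OC)OC | intermediate (not isolated)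
12 | 2-[(1R)-1,3-dimethyl-4-oxo-2-(prop-2-en-1-yl)cyclohex-2-en-1-yl]acetaldehyde | C=CCC1=C(C)C(=O)CC[C@]1(C)CC=O | intermediate
13 | 2-methylbut-2-ene | CC=C(C)C | starting material
14 | 2-[(1R)-1,3-dimethyl-2-(3-methylbut-2-en-1-yl)-4-oxocyclohex-2-en-1-yl]acetaldehyde | CC(C)=CCC1=C(C)C(=O)CC[C@]1(C)CC=O | intermediate
15 | chloro(methyl)aluminium (7R,8S,10R)-3-oxoeudesma-4,11-dien-8α-olate | C=C(C)[C@H]1CC2=C(C)C(=O)CC[C@]2(C)C[C@@H]1O[Al](C)Cl | intermediate (not isolated)
16 | (7R,8S,10R)-8α-hydroxyeudesma-4,11-dien-3-one | C=C(C)[C@H]1CC2=C(C)C(=O)CC[C@]2(C)C[C@@H]1O | intermediate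
17 | (7R,10R)-eudesma-4,11-diene-3,8-dione | C=C(C)[C@H]1CC2=C(C)C(=O)CC[C@]2(C)CC1=O | intermediate
18 | (7R,8R,10R)-8β-hydroxyeudesma-4,11-dien-3-one | C=C(C)[C@H]1CC2=C(C)C(=O)CC[C@]2(C)C[C@H]1O | intermediate
19 | (7R,8R,10R)-8β-acetoxyeudesma-4,11-dien-3-one | C=C(C)[C@H]1CC2=C(C)C(=O)CC[C@]2(C)C[C@H]1OC(C)=O | intermediate
20 | (7R,8R,10R)-8β-acetoxy-12-hydroxyeudesma-4,11(13)-dien-3-one | C=C(CO)[C@H]1CC2=C(C)C(=O)CC[C@]2(C)C[C@H]1OC(C)=O | intermediate
21 | (7R,8R,10R)-8β-acetoxy-3-oxoeudesma-4,11(13)-dien-12-al | C=C(C=O)[C@H]1CC2=C(C)C(=O)CC[C@]2(C)C[C@H]1OC(C)=O | intermediate (not isolated)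
22 | (7R,8R,10R)-8β-acetoxy-3-oxoeudesma-4,11(13)-dien-12-oic acid | C=C(C(=O)O)[C@H]1CC2=C(C)C(=O)CC[C@]2(C)C[C@H]1OC(C)=O | intermediate
23 | methyl (7R,8R,10R)-8β-acetoxy-3-oxoeudesma-4,11(13)-dien-12-oate | C=C(C(=O)OC)[C@H]1CC2=C(C)C(=O)CC[C@]2(C)C[C@H]1OC(C)=O | intermediate
24 | methyl (3S,7R,8R,10R)-8β-acetoxy-3β-hydroxyeudesma-4,11(13)-dien-12-oate | C=C(C(=O)OC)[C@H]1CC2=C(C)[C@@H](O)CC[C@]2(C)C[C@H]1OC(C)=O | intermediate
25 | (E)-3-methylpent-2-enoic acid | CC/C(C)=C/C(=O)O | starting material
26 | methyl (3S,7R,8R,10R)-8β-acetoxy-3β-[(E)-3-methylpent-2-enoyloxy]eudesma-4,11(13)-dien-12-oate (CNP0118541.1) | C=C(C(=O)OC)[C@H]1CC2=C(C)[C@@H](OC(=O)/C=C(\C)CC)CC[C@]2(C)C[C@H]1OC(C)=O | target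

## Step count and risk

Total step count: 17. Longest linear sequence: 17 steps (1 to 26); the route is linear, and 3, 13 and 25 enter as purchased reagents.

**Step 9 (key).** The most likely failure is that the more basic enone oxygen holds the Lewis acid, so the aldehyde is too weakly activated. Methyl transfer from aluminium to the aldehyde, or acid-mediated migration of the C7=C11 alkene toward the enone, could then outrun the closure; a stepwise cationic closure would also erode the C7/C8 selectivity. The fallback makes the same C7–C8 bond by an intramolecular Hosomi–Sakurai reaction, in which a silyl group instead of a proton fixes where the alkene ends. It sets out from 12: cross-metathesis with 2-methylallyl(trimethyl)silane (second-generation Grubbs catalyst RuCl2(H2IMes)(PCy3)(=CHPh), CH2Cl2, 40 °C) should give allylsilane aldehyde F1. TiCl4 in CH2Cl2 at −78 °C should then close ring B through the same chair with loss of the silyl group. The fallback returns to the route at 16.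

**Step 13.** The likely failure is poor site selectivity of the selenium ene step: attack at the C7 methine, oxidation α′ or γ to the enone, or over-oxidation. The fallback replaces oxygen transfer by ene-type allylic chlorination. From 19, NaOCl with CeCl3·7H2O in CH2Cl2/H2O at 0 °C should give allylic chloride F3. Kornblum-type oxidation with N-methylmorpholine N-oxide (NaI cat., MeCN) should convert it into enal 21, where the fallback rejoins the route at the chlorite stage of step 14.

**Step 11.** The likely failure is loss of chemoselectivity, with hydride also reaching the C3 enone. The fallback gives up selectivity in the reduction and restores it in an oxidation. From 17, excess LiBH(s-Bu)3 (THF, −78 → 0 °C) reduces both carbonyls to the diol F2 (8β-hydroxyl, C3 epimers). MnO2 in CH2Cl2 then reoxidises only the allylic C3 alcohol, and the fallback returns at 18.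

**Step 16.** The likely failure is insufficient facial selectivity at C3, because the C4 methyl group perturbs the half-chair; slow conjugate reduction of the acrylate is a lesser concern. The fallback uses both epimers. From 23 the same reduction gives, beside 24, the 3α-alcohol F4, which is separated. Mitsunobu esterification of F4 with 25 (PPh3, diisopropyl azodicarboxylate, toluene, 0 °C) inverts C3 and returns directly at 26, while 24 continues through step 17.

## Further compounds

F1 | step 9 | 2-[(1R)-1,3-dimethyl-2-[3-methyl-4-(trimethylsilyl)but-2-en-1-yl]-4-oxocyclohex-2-en-1-yl]acetaldehyde (E/Z mixture) | C[Si](C)(C)CC(C)=CCC1=C(C)C(=O)CC[C@]1(C)CC=O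
F2 | step 11 | (7R,8R,10R)-eudesma-4,11-diene-3,8β-diol (both C3 epimers) | C=C(C)[C@H]1CC2=C(C)C(O)CC[C@]2(C)C[C@H]1O
F3 | step 13 | (7R,8R,10R)-8β-acetoxy-12-chloroeudesma-4,11(13)-dien-3-one | C=C(CCl)[C@H]1CC2=C(C)C(=O)CC[C@]2(C)C[C@H]1OC(C)=O
F4 | step 16 | methyl (3R,7R,8R,10R)-8β-acetoxy-3α-hydroxyeudesma-4,11(13)-dien-12-oate | C=C(C(=O)OC)[C@H]1CC2=C(C)[C@H](O)CC[C@]2(C)C[C@H]1OC(C)=O
A1 | alternative 1 | methyl 8β-acetoxy-3β-(tert-butyldimethylsilyloxy)eudesma-4,11(13)-dien-12-oate | C=C(C(=O)OC)[C@H]1CC2=C(C)[C@@H](O[Si](C)(C)C(C)(C)C)CC[C@]2(C)C[C@H]1OC(C)=O
A2 | alternative 1 | methyl (1(10)E,4E)-8β-acetoxy-3β-(tert-butyldimethylsilyloxy)germacra-1(10),4,11(13)-trien-12-oate | C=C(C(=O)OC)[C@H]1C/C=C(\C)[C@@H](O[Si](C)(C)C(C)(C)C)CC/C=C(\C)C[C@H]1OC(C)=O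
A3 | alternative 2 | 8α-(tert-butyldimethylsilyloxy)eudesma-1,4,11-trien-3-one | C=C(C)[C@H]1CC2=C(C)C(=O)C=C[C@]2(C)C[C@@H]1O[Si](C)(C)C(C)(C)C
A4 | alternative 2 | (2R,3R)-2-(tert-butyldimethylsilyloxy)-3-[(3-hydroxy-2,6-dimethylphenyl)methyl]-4-methylpent-4-en-1-yl 4-methylbenzenesulfonate | C=C(C)[C@@H](Cc1c(C)c(O)ccc1C)[C@H](COS(=O)(=O)c1ccc(C)cc1)O[Si](C)(C)C(C)(C)C
A5 | alternative 3 | cis-fused 2-methoxy-4a-methyl-6-(trimethylsilyloxy)-4a,5,8,8a-tetrahydronaphthalene-1,4-dione | COC1=CC(=O)[C@]2(C)CC(O[Si](C)(C)C)=CC[C@@H]2C1=O
A6 | alternative 3 | 2-methoxy-5-methyl-1,4-benzoquinone | COC1=CC(=O)C(C)=CC1=O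
A7 | alternative 3 | 2-(trimethylsilyloxy)buta-1,3-diene | C=CC(=C)O[Si](C)(C)C
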